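**Retrosynthetic overview**
1. Target ⇒ triene lactone by a final reagent-controlled epoxidation of the C3=C4 olefin; the exo-methylene and C1 ⇒ a macrocyclic butenolide (copper hydride 1,4-reduction with Mannich trapping, then elimination).
2. Macrocyclic butenolide ⇒ open-chain 4-alkyl-2-silyloxyfuran aldehyde: one dearomatising intramolecular vinylogous Mukaiyama aldol forms the C13–C14 bond, the 14-membered ring and both carbinol stereocentres.
3. Open-chain precursor ⇒ E-selective cross-metathesis (C6=C7) of a hydroxy aldehyde with a silyloxyfuran carrying a skipped-diene chain.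
4. Hydroxy aldehyde ⇒ (S)-linalool (C8 from the chiral pool, C12 by enzymatic conjugate reduction); silyloxyfuran ⇒ furan-3-ylmethanol + pent-1-en-4-yne (carboalumination/coupling, furan → butenolide → silyloxyfuran).
5. Ring order: furan ring (bought) → carbocycle and butenolide in the same step → saturated α-methylene lactone → epoxide last.

Assumption: (S)-(+)-linalool of high enantiomeric purity, furan-3-ylmethanol and pent-1-en-4-yne are bought.
Numbering in macrocycle names (cembrane skeleton): C1 = ring CH carrying C15 (lactone α-carbon; C16 = lactone C=O, C17 = exocyclic carbon); the ring runs C2, C3=C4(CH3), C5, C6=C7, C8(CH3)(OH), C9–C11, C12(CH3), C13(O), C14(lactone O).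

**Step 1**
Reactants: 1 (S)-linalool [(3S)-3,7-dimethylocta-1,6-dien-3-ol]
Product: 2 (2E,6S)-6-hydroxy-2,6-dimethylocta-2,7-dienal
Conditions: SeO2 (1.1 equiv), 1,4-dioxane/EtOH, 80 °C
Reagents that add atoms: selenium dioxide, O=[Se]=O
Why: Riley allylic oxidation (ene reaction, then [2,3]-sigmatropic shift) attacks only the (E)-methyl of the trisubstituted olefin and gives the (E)-enal, leaving the tertiary vinyl carbinol and its stereocentre untouched.

**Step 2**
Reactants: 2 (2E,6S)-6-hydroxy-2,6-dimethylocta-2,7-dienal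
Product: 3 (2S,6S)-6-hydroxy-2,6-dimethyloct-7-enal
Conditions: ene-reductase OYE2 (or a screened (S)-selective homologue), NADP+ (cat.), glucose dehydrogenase, D-glucose, K2HPO4/KH2PO4 buffer pH 7/MTBE, 30 °C
Reagents that add atoms: none
Why: Biocatalytic asymmetric conjugate reduction (old yellow enzyme) adds hydride to C3 and a proton to C2 in trans fashion on the activated C=C only, which sets 2S (the future C12) as known for (E)-2-methyl-2-alkenals and cannot touch the vinyl group.

**Step 3**
Reactants: 4 furan-3-ylmethanol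
Product: 5 3-(bromomethyl)furan
Conditions: PBr3 (0.4 equiv), Et2O, 0 °C; used at once
Reagents that add atoms: phosphorus tribromide, BrP(Br)Br
Why: Standard conversion of a primary furylmethyl alcohol into the bromide by SN2 displacement on the phosphite ester.

**Step 4**
Reactants: 6 pent-1-en-4-yne; 5 3-(bromomethyl)furan
Product: 8 3-[(2E)-3-methylhexa-2,5-dien-1-yl]furan, via alkenylalane 7 (not isolated)
Conditions: Me3Al (2 equiv), Cp2ZrCl2 (0.2 equiv), CH2Cl2, 0 °C to rt; then 5, Pd(PPh3)4 (3 mol%), THF, rt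
Reagents that add atoms: trimethylaluminium, C[Al](C)C
Why: Negishi zirconium-catalysed carboalumination adds CH3 and Al syn across the alkyne (methyl to the internal carbon), and the palladium-catalysed coupling of the alkenylalane with the furylmethyl bromide keeps that geometry, which fixes the E-trisubstituted C3=C4 olefin.

**Step 5**
Reactants: 8 3-[(2E)-3-methylhexa-2,5-dien-1-yl]furan
Product: 11 4-[(2E)-3-methylhexa-2,5-dien-1-yl]furan-2(5H)-one, via furan endoperoxide 9 (not isolated), via hydroxybutenolide 10 (not isolated)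
Conditions: O2, hν (visible), tetraphenylporphyrin (cat.), i-Pr2NEt, CH2Cl2, −78 °C; then NaBH4, EtOH, 0 °C; 1 M HCl work-up
Reagents that add atoms: dioxygen, O=O
Why: Singlet oxygen adds [4+2] to the furan far faster than it reacts with the alkenes, the hindered base removes the less hindered C5–H of the endoperoxide (Kornblum–DeLaMare type) to give the 4-alkyl-5-hydroxybutenolide regioselectively, and NaBH4 reduces its masked aldehyde so that the hydroxy acid relactonises to the β-substituted butenolide.

**Step 6**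
Reactants: 11 4-[(2E)-3-methylhexa-2,5-dien-1-yl]furan-2(5H)-one
Product: 12 triisopropyl({4-[(2E)-3-methylhexa-2,5-dien-1-yl]furan-2-yl}oxy)silane
Conditions: i-Pr3SiOTf (1.1 equiv), Et3N (1.5 equiv), CH2Cl2, 0 °C
Reagents that add atoms: triisopropylsilyl triflate, CC(C)[Si](C(C)C)(C(C)C)OS(=O)(=O)C(F)(F)F
Why: Soft enolisation with O-silylation removes a ring γ-proton because this gives the aromatic 2-silyloxyfuran, and the bulky silyl group makes it stable enough to isolate.

**Step 7**
Reactants: 3 (2S,6S)-6-hydroxy-2,6-dimethyloct-7-enal (2 equiv); 12 triisopropyl({4-[(2E)-3-methylhexa-2,5-dien-1-yl]furan-2-yl}oxy)silane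
Product: 13 (2S,6S,7E,10E)-6-hydroxy-2,6,10-trimethyl-12-{5-[(triisopropylsilyl)oxy]furan-3-yl}dodeca-7,10-dienal
Conditions: RuCl2(H2IMes)(=CH-C6H4-2-O-i-Pr) (second-generation Hoveyda–Grubbs catalyst, 5 mol%), 1,4-benzoquinone (10 mol%), CH2Cl2, 40 °C
Reagents that add atoms: none
Why: Olefin cross-metathesis between an unhindered terminal olefin and a tertiary vinyl carbinol (which does not homodimerise) gives only the E-disubstituted C6=C7 olefin, while the trisubstituted olefin, the aldehyde and the silyloxyfuran do not react.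

**Step 8**
Reactants: 13 (2S,6S,7E,10E)-6-hydroxy-2,6,10-trimethyl-12-{5-[(triisopropylsilyl)oxy]furan-3-yl}dodeca-7,10-dienal
Product: 14 (3E,6E,8S,12S,13R,14R)-8,13-dihydroxycembra-1(15),3,6-trien-16,14-olide
Conditions: slow addition of 13 (syringe pump, 8 h) to BF3·OEt2 (3 equiv), CH2Cl2 (final 1 mM), −78 °C; aq. NaHCO3
Reagents that add atoms: none
Why: Proposed new method: BF3 activates the aldehyde and the electron-rich C5 of the 2-silyloxyfuran, the only strongly nucleophilic π-system in the chain, attacks it through an open transition state at high dilution, so the furan loses its aromaticity as the butenolide and the 14-membered ring form together; with the ring chain (C11) anti to the forming bond the aldehyde is attacked in the Felkin–Anh sense (13R, syn to the C12 methyl) and the usual Lewis-acid syn preference of silyloxyfuran aldols sets 14R; the closest known reactions are the intermolecular BF3-mediated vinylogous Mukaiyama aldol of 2-silyloxyfurans with α-branched aldehydes and the intramolecular silyloxyfuran–aldehyde cycloaldolisations that close five- to seven-membered rings.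

**Step 9**
Reactants: 14 (3E,6E,8S,12S,13R,14R)-8,13-dihydroxycembra-1(15),3,6-trien-16,14-olide
Product: 16 (3E,6E,8S,12S,13R,14R)-13-acetoxy-8-(trimethylsilyloxy)cembra-1(15),3,6-trien-16,14-olide, via monoacetate 15 (not isolated)
Conditions: Ac2O (1.5 equiv), pyridine, DMAP (5 mol%), CH2Cl2, 0 °C; then N-(trimethylsilyl)imidazole (3 equiv), rt
Reagents that add atoms: acetic anhydride, CC(=O)OC(C)=O; N-(trimethylsilyl)imidazole, C[Si](C)(C)n1ccnc1
Why: DMAP-catalysed acetylation takes the secondary C13–OH and not the hindered tertiary C8–OH, which the non-enolising silyl donor then caps so that no acidic proton can quench the enolate of the next step.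

**Step 10**
Reactants: 16 (3E,6E,8S,12S,13R,14R)-13-acetoxy-8-(trimethylsilyloxy)cembra-1(15),3,6-trien-16,14-olide
Product: 19 (1S,3E,6E,8S,12S,13R,14R)-13-acetoxy-17-(dimethylamino)-8-hydroxycembra-3,6-dien-16,14-olide (C15 epimers), via silyl ketene acetal 17 (not isolated), via silylated Mannich base 18 (not isolated)
Conditions: [(Ph3P)CuH]6 (5 mol%), (EtO)2MeSiH (2 equiv), toluene, rt; then CH2=NMe2+ I− (3 equiv), CH2Cl2, 0 °C to rt; cold 1 M HCl (5 min), then NaHCO3
Reagents that add atoms: N,N-dimethylmethyleneiminium iodide (Eschenmoser's salt), C=[N+](C)C.[I-]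
Why: Copper hydride delivers hydride to C1 of the butenolide from the face opposite the C13 branch on C14 (the ansa chain covers the other face), which gives the cis-fused lactone (1S), and the resulting silyl ketene acetal undergoes a Mannich reaction with the iminium salt at C15 (Stryker-type conjugate reduction followed by Eschenmoser aminomethylation), the TMS ether falling off in the acidic work-up.

**Step 11**
Reactants: 19 (1S,3E,6E,8S,12S,13R,14R)-13-acetoxy-17-(dimethylamino)-8-hydroxycembra-3,6-dien-16,14-olide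
Product: 21 (1S,3E,6E,8S,12S,13R,14R)-13-acetoxy-8-hydroxycembra-3,6,15(17)-trien-16,14-olide, via methiodide 20 (not isolated)
Conditions: MeI (excess), MeOH, rt; then NaHCO3 (aq)/CH2Cl2, rt
Reagents that add atoms: none
Why: Quaternisation of the Mannich base followed by mild-base E1cB elimination of trimethylamine (Eschenmoser methylenation) gives the α-methylene lactone without disturbing the acetate or the C1 and C14 stereocentres.

**Step 12**
Reactants: 21 (1S,3E,6E,8S,12S,13R,14R)-13-acetoxy-8-hydroxycembra-3,6,15(17)-trien-16,14-olide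
Product: 22 (1S,3R,4R,6E,8S,12S,13R,14R)-13-acetoxy-3,4-epoxy-8-hydroxycembra-6,15(17)-dien-16,14-olide (CNP0202356.4)
Conditions: D-fructose-derived Shi ketone (0.3 equiv), KHSO5 (as 2KHSO5·KHSO4·K2SO4, 1.3 equiv), K2CO3, Bu4NHSO4, MeCN/CH2(OMe)2/aq. Na2B4O7 buffer (pH about 10.5), 0 °C, 1.5 h
Reagents that add atoms: potassium peroxymonosulfate, [K+].[O-]S(=O)(=O)OO
Why: Shi asymmetric epoxidation by the chiral dioxirane picks the electron-rich E-trisubstituted C3=C4 olefin over the carbinol-flanked disubstituted olefin and the electron-poor exo-methylene, and the D-fructose-derived ketone gives the (3R,4R)-epoxide through the spiro transition state.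

**Compound list**
1 | (S)-linalool, (3S)-3,7-dimethylocta-1,6-dien-3-ol | CC(C)=CCC[C@](C)(O)C=C | starting material
2 | (2E,6S)-6-hydroxy-2,6-dimethylocta-2,7-dienal | O=C/C(C)=C/CC[C@](C)(O)C=C | intermediate
3 | (2S,6S)-6-hydroxy-2,6-dimethyloct-7-enal | O=C[C@@H](C)CCC[C@](C)(O)C=C | intermediate
4 | furan-3-ylmethanol | OCc1ccoc1 | starting material
5 | 3-(bromomethyl)furan | BrCc1ccoc1 | intermediate
6 | pent-1-en-4-yne | C=CCC#C | starting material
7 | dimethyl[(1E)-2-methylpenta-1,4-dien-1-yl]alane | C=CC/C(C)=C/[Al](C)C | intermediate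
8 | 3-[(2E)-3-methylhexa-2,5-dien-1-yl]furan | C=CC/C(C)=C/Cc1ccoc1 | intermediate
9 | 5-[(2E)-3-methylhexa-2,5-dien-1-yl]-2,3,7-trioxabicyclo[2.2.1]hept-5-ene | C=CC/C(C)=C/CC1=CC2OOC1O2 | intermediate
10 | 5-hydroxy-4-[(2E)-3-methylhexa-2,5-dien-1-yl]furan-2(5H)-one (C5 epimers) | C=CC/C(C)=C/CC1=CC(=O)OC1O | intermediate
11 | 4-[(2E)-3-methylhexa-2,5-dien-1-yl]furan-2(5H)-one | C=CC/C(C)=C/CC1=CC(=O)OC1 | intermediate
12 | triisopropyl({4-[(2E)-3-methylhexa-2,5-dien-1-yl]furan-2-yl}oxy)silane | C=CC/C(C)=C/Cc1coc(O[Si](C(C)C)(C(C)C)C(C)C)c1 | intermediate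
13 | (2S,6S,7E,10E)-6-hydroxy-2,6,10-trimethyl-12-{5-[(triisopropylsilyl)oxy]furan-3-yl}dodeca-7,10-dienal | O=C[C@@H](C)CCC[C@](C)(O)/C=C/C/C(C)=C/Cc1coc(O[Si](C(C)C)(C(C)C)C(C)C)c1 | intermediate
14 | (3E,6E,8S,12S,13R,14R)-8,13-dihydroxycembra-1(15),3,6-trien-16,14-olide (butenolide fused to the 14-membered ring) | O=C1O[C@H]2[C@H](O)[C@@H](C)CCC[C@](C)(O)/C=C/C/C(C)=C/CC2=C1 | intermediate
15 | (3E,6E,8S,12S,13R,14R)-13-acetoxy-8-hydroxycembra-1(15),3,6-trien-16,14-olide | O=C1O[C@H]2[C@H](OC(C)=O)[C@@H](C)CCC[C@](C)(O)/C=C/C/C(C)=C/CC2=C1 | intermediate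
16 | (3E,6E,8S,12S,13R,14R)-13-acetoxy-8-(trimethylsilyloxy)cembra-1(15),3,6-trien-16,14-olide | O=C1O[C@H]2[C@H](OC(C)=O)[C@@H](C)CCC[C@](C)(O[Si](C)(C)C)/C=C/C/C(C)=C/CC2=C1 | intermediate
17 | diethoxy(methyl)silyl ketene acetal of the (1S)-dihydro lactone of 16 | C1=C(O[Si](C)(OCC)OCC)O[C@H]2[C@H](OC(C)=O)[C@@H](C)CCC[C@](C)(O[Si](C)(C)C)/C=C/C/C(C)=C/C[C@@H]12 | intermediate
18 | (1S,3E,6E,8S,12S,13R,14R)-13-acetoxy-17-(dimethylamino)-8-(trimethylsilyloxy)cembra-3,6-dien-16,14-olide (C15 epimers) | CN(C)CC1C(=O)O[C@H]2[C@H](OC(C)=O)[C@@H](C)CCC[C@](C)(O[Si](C)(C)C)/C=C/C/C(C)=C/C[C@@H]12 | intermediate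
19 | (1S,3E,6E,8S,12S,13R,14R)-13-acetoxy-17-(dimethylamino)-8-hydroxycembra-3,6-dien-16,14-olide (C15 epimers) | CN(C)CC1C(=O)O[C@H]2[C@H](OC(C)=O)[C@@H](C)CCC[C@](C)(O)/C=C/C/C(C)=C/C[C@@H]12 | intermediate
20 | N-methyl iodide (trimethylammonium salt) of 19 | C[N+](C)(C)CC1C(=O)O[C@H]2[C@H](OC(C)=O)[C@@H](C)CCC[C@](C)(O)/C=C/C/C(C)=C/C[C@@H]12.[I-] | intermediate
21 | (1S,3E,6E,8S,12S,13R,14R)-13-acetoxy-8-hydroxycembra-3,6,15(17)-trien-16,14-olide | C=C1C(=O)O[C@H]2[C@H](OC(C)=O)[C@@H](C)CCC[C@](C)(O)/C=C/C/C(C)=C/C[C@@H]12 | intermediate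
22 | (1S,3R,4R,6E,8S,12S,13R,14R)-13-acetoxy-3,4-epoxy-8-hydroxycembra-6,15(17)-dien-16,14-olide | C=C1C(=O)O[C@H]2[C@H](OC(C)=O)[C@@H](C)CCC[C@](C)(O)/C=C/C[C@@]3(C)O[C@@H]3C[C@@H]12 | target

**Step count**
Total: 12 steps. Longest linear sequence: 10 steps (steps 3 to 12, from furan-3-ylmethanol).

**Steps most likely to fail and fallbacks**

Step 8 (dearomatising macrocyclisation). The risks are oligomerisation, ionisation of the free tertiary allylic alcohol by BF3, and ring strain overriding the Felkin/syn preference. The fallback sets out from 3 and 12 and comes back at 14. The aldol is run between the two fragments first (BF3·OEt2, CH2Cl2, −78 °C), where open-chain Felkin and syn selectivity are well precedented, to give the open-chain butenolide diol F1. The ring is then closed at C6=C7 by ring-closing metathesis (RuCl2(H2IMes)(PCy3)(=CHPh), second-generation Grubbs catalyst, CH2Cl2, 1 mM, 40 °C), where the tertiary carbinol flank favours the E olefin, to give 14.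

Step 10 (conjugate reduction with Mannich trapping). The risks are incomplete trapping of the silyl ketene acetal and poor face selectivity at C1 inside the ring. The fallback sets out from 14 and comes back at 21. It separates the two events and uses strong-base enolate chemistry on the unprotected diol:
- 14 is reduced with proton quench (CuCl/NaOt-Bu/p-tol-BINAP, polymethylhydrosiloxane, t-BuOH; the ligand enantiomer that reinforces attack anti to C13 is chosen by trial) to the saturated cis-lactone diol F2.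
- The trianion of F2 (LDA, 3.3 equiv, THF, −78 °C) is aminomethylated with Eschenmoser's salt to the Mannich base diol F3.
- MeI gives the methiodide F4, and NaHCO3 then gives the α-methylene lactone diol F5.
- Selective acetylation of the secondary hydroxyl (Ac2O, pyridine, DMAP, 0 °C) gives 21.

Step 12 (late epoxidation). The risk is that the ring exposes only one face of the C3=C4 olefin and overrides the catalyst, giving the (3S,4S)-epoxide. The fallback sets out from 21 and comes back at 22. It inverts the facial outcome: NBS in THF/H2O at 0 °C puts bromine on the exposed face and water anti at the tertiary carbon, giving the bromohydrin F6. Ring closure with K2CO3 in MeCN then places the oxygen on the opposite face and gives 22.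

**Further compounds**
F1 | step 8 | (5R)-5-[(1R,2S,6S)-1,6-dihydroxy-2,6-dimethyloct-7-en-1-yl]-4-[(2E)-3-methylhexa-2,5-dien-1-yl]furan-2(5H)-one | C=CC/C(C)=C/CC1=CC(=O)O[C@H]1[C@H](O)[C@@H](C)CCC[C@](C)(O)C=C
F2 | step 10 | (1S,3E,6E,8S,12S,13R,14R)-8,13-dihydroxycembra-3,6-dien-16,14-olide | C1C(=O)O[C@H]2[C@H](O)[C@@H](C)CCC[C@](C)(O)/C=C/C/C(C)=C/C[C@@H]12
F3 | step 10 | (1S,3E,6E,8S,12S,13R,14R)-17-(dimethylamino)-8,13-dihydroxycembra-3,6-dien-16,14-olide (C15 epimers) | CN(C)CC1C(=O)O[C@H]2[C@H](O)[C@@H](C)CCC[C@](C)(O)/C=C/C/C(C)=C/C[C@@H]12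
F4 | step 10 | N-methyl iodide (trimethylammonium salt) of F3 | C[N+](C)(C)CC1C(=O)O[C@H]2[C@H](O)[C@@H](C)CCC[C@](C)(O)/C=C/C/C(C)=C/C[C@@H]12.[I-]
F5 | step 10 | (1S,3E,6E,8S,12S,13R,14R)-8,13-dihydroxycembra-3,6,15(17)-trien-16,14-olide | C=C1C(=O)O[C@H]2[C@H](O)[C@@H](C)CCC[C@](C)(O)/C=C/C/C(C)=C/C[C@@H]12
F6 | step 12 | (1S,3S,4R,6E,8S,12S,13R,14R)-13-acetoxy-3-bromo-4,8-dihydroxycembra-6,15(17)-dien-16,14-olide | C=C1C(=O)O[C@H]2[C@H](OC(C)=O)[C@@H](C)CCC[C@](C)(O)/C=C/C[C@@](C)(O)[C@@H](Br)C[C@@H]12
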